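The route rests on making the cyclobutane bond between the two ring-fusion carbons, C1 (next to quaternary C11) and C9 (next to the methylene-bearing C8), by photochemical Wolff ring contraction. The step exploits that C9 of the four-membered ring carries a carbonyl-level carbon, C8, outside that ring. In the precursor, a 2-diazocyclopentanone with ring C8(=O)–C9(=N2)–C10–C11–C1, C8 is a ring member; it is expelled as an ester on C9 while C1 migrates to C9 with retention. The precursor arises from enantioselective conjugate addition and enolate alkylation on 3-methylcyclopentenone. Afterwards the nine-membered ring is closed by palladium-catalysed allylic alkylation and the dioxin hemiketal by closure of a Z-γ-hydroperoxy enone.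

Key step: step 9

Remark on numbering: cyclobutane C1 (CH bonded to C2), C9 (CH bonded to C8), C10 (CH2), C11 (quaternary, CH3 and C12); nine-membered ring C1–C2–C3–C4(CH3)–C5–C6–C7–C8(=CH2)–C9; dioxin C12 (hemiketal), C13=C14, C15 (CH3 and CH2OAc).

Remark on the chemistry: the hemiketal carbon C12 equilibrates by ring–chain tautomerism, and the target epimer (OH cis to CH2OAc) is assumed to be the favoured one. The lipase in step 17 is assumed, after screening, to give the (R)-monoacetate; acylation of the corresponding diol is the enantiocomplementary mode.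

Step 1
Reactants: 1 ethynylmagnesium bromide; 2 benzylchlorodimethylsilane
Product: 3 benzyl(ethynyl)dimethylsilane
Conditions: THF, 0 °C → rt
Reagents that add atoms: none
Why: Substitution at silicon by the alkynyl Grignard reagent gives the ethynylsilane; no stereocentre is involved.

Step 2
Reactants: 4 (but-3-yn-1-yloxy)(tert-butyl)dimethylsilane
Product: 6 (E)-5-[(tert-butyldimethylsilyl)oxy]-3-methylpent-2-en-1-ol, via alkenylalane 5 (not isolated)
Conditions: Me3Al, Cp2ZrCl2 (cat.), CH2Cl2, 0 °C → rt; then (CH2O)n, rt; aq. work-up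
Reagents that add atoms: trimethylaluminium C[Al](C)C; formaldehyde (as paraformaldehyde) C=O
Why: Zirconium-catalysed syn-carboalumination (Negishi carboalumination) adds methyl and aluminium cis across the alkyne, and the alkenylalane is hydroxymethylated with retention, which fixes the E geometry of the future C4=C5 alkene.

Step 3
Reactants: 6 (E)-5-[(tert-butyldimethylsilyl)oxy]-3-methylpent-2-en-1-ol; 7 4-methoxyphenol
Product: 8 tert-butyl{[(3E)-5-(4-methoxyphenoxy)-3-methylpent-3-en-1-yl]oxy}dimethylsilane
Conditions: PPh3, DIAD, THF, 0 °C → rt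
Reagents that add atoms: none
Why: Mitsunobu etherification (SN2 at the primary allylic carbon C6) installs an aryloxy group that is inert to bases and nucleophiles and later serves as the allylic leaving group.

Step 4
Reactants: 8 silyl ether
Product: 9 (E)-5-(4-methoxyphenoxy)-3-methylpent-3-en-1-ol
Conditions: n-Bu4NF, THF, 0 °C → rt
Reagents that add atoms: none
Why: Fluoride-mediated desilylation frees the homoallylic alcohol without touching the aryl allyl ether.

Step 5
Reactants: 9 (E)-5-(4-methoxyphenoxy)-3-methylpent-3-en-1-ol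
Product: 10 (E)-5-(4-methoxyphenoxy)-3-methylpent-3-en-1-yl trifluoromethanesulfonate
Conditions: Tf2O, 2,6-lutidine, CH2Cl2, −78 °C; cold work-up, used at once
Reagents that add atoms: trifluoromethanesulfonic anhydride O=S(=O)(OS(=O)(=O)C(F)(F)F)C(F)(F)F
Why: O-Sulfonylation of the primary alcohol gives a highly reactive alkylating agent whose alkene is deactivated toward π-participation by the allylic aryloxy group.

Step 6
Reactants: 11 3-methylcyclopent-2-en-1-one; 3 benzyl(ethynyl)dimethylsilane
Product: 14 (S)-benzyl(dimethyl){1-[1-methyl-3-(trimethylsilyloxy)cyclopent-2-en-1-yl]ethenyl}silane, via alkenylalane 12 (not isolated), via aluminium enolate 13 (not isolated)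
Conditions: 3, (i-Bu)2AlH, hexane/THF, 55 °C; then 11, Cu(OTf)2 (5 mol %), chiral sulfonate-bearing N-heterocyclic carbene ligand (5 mol %, from its imidazolinium salt), THF, −78 → −15 °C; then Me3SiOTf, −78 → 0 °C
Reagents that add atoms: trimethylsilyl trifluoromethanesulfonate C[Si](C)(C)OS(=O)(=O)C(F)(F)F
Why: Silicon-directed hydroalumination gives the 1-silylvinylalane, whose copper-catalysed enantioselective conjugate addition creates quaternary C11 (S) under ligand control; silylation then traps the enolate regiospecifically on the C1 side.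

Step 7
Reactants: 14 trimethylsilyl enol ether; 10 homoallylic triflate
Product: 16 (2R,3S)-3-[1-(benzyldimethylsilyl)ethenyl]-2-[(3E)-5-(4-methoxyphenoxy)-3-methylpent-3-en-1-yl]-3-methylcyclopentan-1-one, via lithium enolate 15 (not isolated)
Conditions: MeLi, THF, 0 °C; then 10, DMPU, −78 → −30 °C
Reagents that add atoms: none
Why: Methyllithium regenerates the regiodefined lithium enolate, and C-alkylation by the primary triflate occurs anti to the bulky silylvinyl group, so the C1 chain ends cis to the C11 methyl group, which is also the thermodynamic arrangement.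

Step 8
Reactants: 16 cyclopentanone
Product: 18 (2R,3S)-3-[1-(benzyldimethylsilyl)ethenyl]-5-diazo-2-[(3E)-5-(4-methoxyphenoxy)-3-methylpent-3-en-1-yl]-3-methylcyclopentan-1-one, via trifluoroacetyl ketone 17 (not isolated)
Conditions: LiN(SiMe3)2, THF, −78 °C; CF3CO2CH2CF3; aq. HCl work-up; then MsN3, Et3N, H2O, MeCN, rt
Reagents that add atoms: methanesulfonyl azide CS(=O)(=O)N=[N+]=[N-]
Why: Kinetic deprotonation at the unhindered C9 methylene, trifluoroacetylation and detrifluoroacetylative diazo transfer (Regitz-type) place the diazo group on C9 and leave the C1 stereocentre untouched.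

Step 9
Reactants: 18 2-diazocyclopentanone
Product: 21 methyl (1R,2S,3S)-3-[1-(benzyldimethylsilyl)ethenyl]-2-[(3E)-5-(4-methoxyphenoxy)-3-methylpent-3-en-1-yl]-3-methylcyclobutane-1-carboxylate, via ketene 19 (not isolated), via cis ester 20 (not isolated)
Conditions: hν (350 nm, Pyrex), MeOH, 0 °C; then NaOMe (0.2 equiv), MeOH, rt
Reagents that add atoms: methanol CO
Why: Photolysis expels N2 from the s-cis-locked diazo ketone and C1 migrates from the carbonyl carbon C8 to the diazo carbon C9 (Wolff rearrangement, concerted or through the singlet carbene), giving ketene 19, which methanol captures as the ester. The closest known reaction type is the photochemical Wolff ring contraction of 2-diazocyclopentanones to cyclobutanecarboxylates. The four-membered ring C1–C9–C10–C11 is closed by this 1,2-shift, a contraction of the five-membered ring with C8 expelled from it, not an exo or endo cyclisation. C1 migrates with retention, so its configuration from step 7 is carried over and C11 is untouched; C9 is created when the enol ketonises, kinetically cis, and methoxide equilibration then places the ester trans to the C1 chain. The step needs the diazo group on C9 and not on C1, which step 8 secures by kinetic deprotonation of the unhindered methylene. It also needs rearrangement to outrun carbene insertion or cyclopropanation, which the fixed s-cis geometry and the protic trap favour.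

Step 10
Reactants: 21 cyclobutane methyl ester
Product: 22 1-{(1R,2S,3S)-3-[1-(benzyldimethylsilyl)ethenyl]-2-[(3E)-5-(4-methoxyphenoxy)-3-methylpent-3-en-1-yl]-3-methylcyclobutyl}-2-(phenylsulfonyl)ethan-1-one
Conditions: PhSO2CH3, n-BuLi (2.3 equiv each), THF, −78 → 0 °C; aq. NH4Cl
Reagents that add atoms: methyl phenyl sulfone CS(=O)(=O)c1ccccc1
Why: Claisen-type acylation of lithiated methyl phenyl sulfone by the ester gives the β-keto sulfone (C7 now attached to C8), whose enolate formation in situ protects C9 from epimerisation.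

Step 11
Reactants: 22 β-keto sulfone
Product: 23 (1S,4E,9R,11S)-11-[1-(benzyldimethylsilyl)ethenyl]-4,11-dimethyl-7-(phenylsulfonyl)bicyclo[7.2.0]undec-4-en-8-one (C7 epimers)
Conditions: Pd(PPh3)4 (10 mol %), THF, 65 °C, 2 mM, syringe-pump addition
Reagents that add atoms: none
Why: Zerovalent palladium ionises the allyl aryl ether, and the soft β-keto sulfone carbon C7 attacks the less substituted terminus C6 of the π-allyl complex (intramolecular Tsuji–Trost allylic alkylation), closing the nine-membered ring with the E geometry of C4=C5 retained; the released phenoxide serves as base.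

Step 12
Reactants: 23 cyclic β-keto sulfone
Product: 24 (1S,4E,9R,11S)-11-[1-(benzyldimethylsilyl)ethenyl]-4,11-dimethylbicyclo[7.2.0]undec-4-en-8-one
Conditions: SmI2, THF/MeOH, −78 °C
Reagents that add atoms: none
Why: Electron transfer from divalent samarium cleaves the C–S bond α to the ketone (reductive desulfonylation), which also removes the C7 stereocentre.

Step 13
Reactants: 24 bicyclic ketone
Product: 25 benzyl(dimethyl){1-[(1S,4E,9R,11S)-4,11-dimethyl-8-methylidenebicyclo[7.2.0]undec-4-en-11-yl]ethenyl}silane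
Conditions: Ph3PCH3Br, KN(SiMe3)2, toluene/THF, 0 → 60 °C
Reagents that add atoms: methyltriphenylphosphonium bromide C[P+](c1ccccc1)(c1ccccc1)c1ccccc1.[Br-]
Why: Wittig methylenation installs the exocyclic C8 methylene; any base-mediated equilibration at C9 favours the trans ring fusion already present.

Step 14
Reactants: 25 alkenylsilane
Product: 27 1-[(1S,4E,9R,11S)-4,11-dimethyl-8-methylidenebicyclo[7.2.0]undec-4-en-11-yl]ethan-1-one, via silanol 26 (not isolated)
Conditions: n-Bu4NF, THF, 0 °C; then KHCO3, 30% aq. H2O2, MeOH, rt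
Reagents that add atoms: hydrogen peroxide OO
Why: Fluoride-triggered debenzylation gives the silanol, and Tamao–Fleming oxidation of the alkenyl C–Si bond delivers the enol and hence the C12 methyl ketone under nucleophilic conditions that leave both alkenes alone.

Step 15
Reactants: 28 2-methylidenepropane-1,3-diyl diacetate
Product: 30 2-hydroperoxy-2-methylpropane-1,3-diyl diacetate, via triethylsilyl peroxide 29 (not isolated)
Conditions: Co(thd)2 (thd = 2,2,6,6-tetramethylheptane-3,5-dionate, 5 mol %), O2 (1 atm), Et3SiH, ClCH2CH2Cl, rt; then HF·pyridine, THF, 0 °C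
Reagents that add atoms: dioxygen O=O
Why: Cobalt-catalysed Mukaiyama–Isayama hydroperoxysilylation adds hydrogen and dioxygen across the 1,1-disubstituted alkene in the Markovnikov sense through the tertiary radical, and fluoride frees the hydroperoxide; the product is achiral.

Step 16
Reactants: 30 hydroperoxide
Product: 31 2-[(2-methoxypropan-2-yl)peroxy]-2-methylpropane-1,3-diyl diacetate
Conditions: 2-methoxypropene, PPTS (cat.), CH2Cl2, 0 °C
Reagents that add atoms: 2-methoxypropene C=C(C)OC
Why: Acid-catalysed addition of the hydroperoxide to the enol ether gives a peroxyketal that is stable to bases and enolates and cannot migrate.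

Step 17
Reactants: 31 prochiral diacetate
Product: 32 (R)-3-hydroxy-2-[(2-methoxypropan-2-yl)peroxy]-2-methylpropyl acetate
Conditions: lipase from Burkholderia cepacia (Amano PS), 0.1 M phosphate buffer pH 7, MTBE, 25 °C, pH-stat (NaOH)
Reagents that add atoms: none
Why: A lipase (serine hydrolase) hydrolyses one of the two enantiotopic acetates (enzymatic desymmetrisation of a prochiral diacetate), which sets the quaternary peroxide carbon C15 and leaves the acetate that the target needs.

Step 18
Reactants: 32 monoacetate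
Product: 33 (S)-2-[(2-methoxypropan-2-yl)peroxy]-2-methyl-3-oxopropyl acetate
Conditions: Dess–Martin periodinane, NaHCO3, CH2Cl2, 0 °C → rt
Reagents that add atoms: none
Why: Dess–Martin oxidation of the primary alcohol gives an aldehyde with no α-hydrogen, so C15 cannot epimerise.

Step 19
Reactants: 27 methyl ketone; 33 peroxy aldehyde
Product: 34 β-hydroxy ketone: 3-hydroxy-2-[(2-methoxypropan-2-yl)peroxy]-2-methyl-5-oxo-5-[(1S,4E,9R,11S)-4,11-dimethyl-8-methylidenebicyclo[7.2.0]undec-4-en-11-yl]pentyl acetate (C14 epimers; C15 as in 33)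
Conditions: LiN(i-Pr)2, THF, −78 °C; then 33; AcOH quench at −78 °C
Reagents that add atoms: none
Why: Aldol addition of the lithium enolate of the methyl ketone, which can enolise on one side only, to the non-enolisable aldehyde forms the C13–C14 bond; the cold quench prevents acetyl migration to the new alkoxide.

Step 20
Reactants: 34 β-hydroxy ketone
Product: 36 (E)-enone: C11–C12(=O)–C13H=C14H–C15(CH3)(CH2OAc)–OO–C(CH3)2OCH3 on the bicyclic core of 27, via mesylate 35 (not isolated)
Conditions: MsCl, Et3N, CH2Cl2, −20 °C; then DBU, 0 °C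
Reagents that add atoms: none
Why: Mesylation followed by E1cB elimination gives the E-enone; the tertiary peroxide carbon bears no hydrogen, so base-induced peroxide fragmentation is excluded.

Step 21
Reactants: 36 (E)-enone peroxyketal
Product: 39 peroxy-hemiketal with the C4=C5 alkene: 3,6-dihydro-1,2-dioxin closed between C12 (OH, R) and C15 (CH3 and CH2OAc, R) on the bicyclic core, via E hydroperoxide 37 (not isolated), via Z hydroperoxide 38 (not isolated)
Conditions: AcOH/THF/H2O (4:2:1), rt; concentrate; then hν (350 nm), degassed MeCN, 0 °C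
Reagents that add atoms: none
Why: Mild acid hydrolysis of the peroxyketal frees the hydroperoxide; photochemical E→Z isomerisation of the enone then lets it add to the C12 ketone (6-exo-trig hemiketalisation), which drains the Z isomer. C12 is set under thermodynamic control with OH pseudo-axial and CH2OAc pseudo-equatorial.

Step 22
Reactants: 39 diene peroxy-hemiketal
Product: 40 target CNP0169860.1, (1S,4S,5S,9R,11S)-4,5-epoxide
Conditions: mCPBA (1.05 equiv), NaHCO3, CH2Cl2, 0 °C
Reagents that add atoms: 3-chloroperoxybenzoic acid O=C(OO)c1cccc(Cl)c1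
Why: Prilezhaev epoxidation should take the strained E-trisubstituted C4=C5 alkene well before the exocyclic methylene or the dioxin alkene, with attack on the exposed outer face of the preferred ring conformer (the face selectivity known for the parent caryophyllene skeleton), giving the trans-epoxide of the required relative configuration.

Compound list
1 | ethynylmagnesium bromide | C#C[Mg]Br | starting material
2 | benzylchlorodimethylsilane | C[Si](C)(Cl)Cc1ccccc1 | starting material
3 | benzyl(ethynyl)dimethylsilane | C#C[Si](C)(C)Cc1ccccc1 | intermediate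
4 | (but-3-yn-1-yloxy)(tert-butyl)dimethylsilane | C#CCCO[Si](C)(C)C(C)(C)C | starting material
5 | dimethyl[(1E)-4-(tert-butyldimethylsilyloxy)-2-methylbut-1-en-1-yl]aluminium | C[Al](C)/C=C(C)/CCO[Si](C)(C)C(C)(C)C | intermediate
6 | (E)-5-[(tert-butyldimethylsilyl)oxy]-3-methylpent-2-en-1-ol | OC/C=C(C)/CCO[Si](C)(C)C(C)(C)C | intermediate
7 | 4-methoxyphenol | COc1ccc(O)cc1 | starting material
8 | tert-butyl{[(3E)-5-(4-methoxyphenoxy)-3-methylpent-3-en-1-yl]oxy}dimethylsilane | COc1ccc(OC/C=C(C)/CCO[Si](C)(C)C(C)(C)C)cc1 | intermediate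
9 | (E)-5-(4-methoxyphenoxy)-3-methylpent-3-en-1-ol | COc1ccc(OC/C=C(C)/CCO)cc1 | intermediate
10 | (E)-5-(4-methoxyphenoxy)-3-methylpent-3-en-1-yl trifluoromethanesulfonate | COc1ccc(OC/C=C(C)/CCOS(=O)(=O)C(F)(F)F)cc1 | intermediate
11 | 3-methylcyclopent-2-en-1-one | CC1=CC(=O)CC1 | starting material
12 | [1-(benzyldimethylsilyl)ethenyl]bis(2-methylpropyl)aluminium | C=C([Al](CC(C)C)CC(C)C)[Si](C)(C)Cc1ccccc1 | intermediate
13 | diisobutylaluminium enolate of (S)-3-[1-(benzyldimethylsilyl)ethenyl]-3-methylcyclopentanone (enolate toward C1) | CC(C)C[Al](CC(C)C)OC1=C[C@@](C)(C(=C)[Si](C)(C)Cc2ccccc2)CC1 | intermediate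
14 | (S)-benzyl(dimethyl){1-[1-methyl-3-(trimethylsilyloxy)cyclopent-2-en-1-yl]ethenyl}silane | C[Si](C)(C)OC1=C[C@@](C)(C(=C)[Si](C)(C)Cc2ccccc2)CC1 | intermediate
15 | lithium enolate corresponding to 14 | [Li]OC1=C[C@@](C)(C(=C)[Si](C)(C)Cc2ccccc2)CC1 | intermediate
16 | (2R,3S)-3-[1-(benzyldimethylsilyl)ethenyl]-2-[(3E)-5-(4-methoxyphenoxy)-3-methylpent-3-en-1-yl]-3-methylcyclopentan-1-one (chain cis to the ring methyl) | O=C1CC[C@](C)(C(=C)[Si](C)(C)Cc2ccccc2)[C@H]1CC/C(C)=C/COc1ccc(OC)cc1 | intermediate
17 | 5-(trifluoroacetyl) derivative of 16 (C5 unassigned, enolised) | O=C1C(C(=O)C(F)(F)F)C[C@](C)(C(=C)[Si](C)(C)Cc2ccccc2)[C@H]1CC/C(C)=C/COc1ccc(OC)cc1 | intermediate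
18 | (2R,3S)-5-diazo derivative of 16 | O=C1C(=[N+]=[N-])C[C@](C)(C(=C)[Si](C)(C)Cc2ccccc2)[C@H]1CC/C(C)=C/COc1ccc(OC)cc1 | intermediate
19 | cyclobutylidene ketene from ring contraction of 18 | O=C=C1C[C@](C)(C(=C)[Si](C)(C)Cc2ccccc2)[C@H]1CC/C(C)=C/COc1ccc(OC)cc1 | intermediate
20 | methyl (1S,2S,3S)-cyclobutanecarboxylate, ester cis to the C2 chain (C9 epimer of 21) | COC(=O)[C@H]1C[C@](C)(C(=C)[Si](C)(C)Cc2ccccc2)[C@H]1CC/C(C)=C/COc1ccc(OC)cc1 | intermediate
21 | methyl (1R,2S,3S)-3-[1-(benzyldimethylsilyl)ethenyl]-2-[(3E)-5-(4-methoxyphenoxy)-3-methylpent-3-en-1-yl]-3-methylcyclobutane-1-carboxylate (ester trans to chain) | COC(=O)[C@@H]1C[C@](C)(C(=C)[Si](C)(C)Cc2ccccc2)[C@H]1CC/C(C)=C/COc1ccc(OC)cc1 | intermediate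
22 | β-keto sulfone: 1-[(1R,2S,3S)-cyclobutyl as in 21]-2-(phenylsulfonyl)ethan-1-one | O=C(CS(=O)(=O)c1ccccc1)[C@@H]1C[C@](C)(C(=C)[Si](C)(C)Cc2ccccc2)[C@H]1CC/C(C)=C/COc1ccc(OC)cc1 | intermediate
23 | (1S,4E,9R,11S)-11-[1-(benzyldimethylsilyl)ethenyl]-4,11-dimethyl-7-(phenylsulfonyl)bicyclo[7.2.0]undec-4-en-8-one (C7 epimers) | O=C1C(S(=O)(=O)c3ccccc3)C/C=C(C)/CC[C@H]2[C@H]1C[C@]2(C)C(=C)[Si](C)(C)Cc1ccccc1 | intermediate
24 | (1S,4E,9R,11S)-11-[1-(benzyldimethylsilyl)ethenyl]-4,11-dimethylbicyclo[7.2.0]undec-4-en-8-one | O=C1CC/C=C(C)/CC[C@H]2[C@H]1C[C@]2(C)C(=C)[Si](C)(C)Cc1ccccc1 | intermediate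
25 | benzyl(dimethyl){1-[(1S,4E,9R,11S)-4,11-dimethyl-8-methylidenebicyclo[7.2.0]undec-4-en-11-yl]ethenyl}silane | C=C1CC/C=C(C)/CC[C@H]2[C@H]1C[C@]2(C)C(=C)[Si](C)(C)Cc1ccccc1 | intermediate
26 | dimethylsilanol corresponding to 25 (benzyl replaced by OH) | C=C1CC/C=C(C)/CC[C@H]2[C@H]1C[C@]2(C)C(=C)[Si](C)(C)O | intermediate
27 | 1-[(1S,4E,9R,11S)-4,11-dimethyl-8-methylidenebicyclo[7.2.0]undec-4-en-11-yl]ethan-1-one | C=C1CC/C=C(C)/CC[C@H]2[C@H]1C[C@]2(C)C(C)=O | intermediate
28 | 2-methylidenepropane-1,3-diyl diacetate | C=C(COC(C)=O)COC(C)=O | starting material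
29 | 2-methyl-2-(triethylsilylperoxy)propane-1,3-diyl diacetate | CC[Si](CC)(CC)OOC(C)(COC(C)=O)COC(C)=O | intermediate
30 | 2-hydroperoxy-2-methylpropane-1,3-diyl diacetate | CC(COC(C)=O)(COC(C)=O)OO | intermediate
31 | 2-[(2-methoxypropan-2-yl)peroxy]-2-methylpropane-1,3-diyl diacetate | COC(C)(C)OOC(C)(COC(C)=O)COC(C)=O | intermediate
32 | (R)-3-hydroxy-2-[(2-methoxypropan-2-yl)peroxy]-2-methylpropyl acetate | OC[C@](C)(COC(C)=O)OOC(C)(C)OC | intermediate
33 | (S)-2-[(2-methoxypropan-2-yl)peroxy]-2-methyl-3-oxopropyl acetate | O=C[C@](C)(COC(C)=O)OOC(C)(C)OC | intermediate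
34 | aldol adduct of 27 and 33 (C14 carbinol epimers) | C=C1CC/C=C(C)/CC[C@H]2[C@H]1C[C@]2(C)C(=O)CC(O)[C@](C)(COC(C)=O)OOC(C)(C)OC | intermediate
35 | C14 methanesulfonate of 34 | C=C1CC/C=C(C)/CC[C@H]2[C@H]1C[C@]2(C)C(=O)CC(OS(C)(=O)=O)[C@](C)(COC(C)=O)OOC(C)(C)OC | intermediate
36 | (E)-enone with protected γ-peroxide | C=C1CC/C=C(C)/CC[C@H]2[C@H]1C[C@]2(C)C(=O)/C=C/[C@](C)(COC(C)=O)OOC(C)(C)OC | intermediate
37 | (E)-γ-hydroperoxy enone | C=C1CC/C=C(C)/CC[C@H]2[C@H]1C[C@]2(C)C(=O)/C=C/[C@](C)(COC(C)=O)OO | intermediate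
38 | (Z)-γ-hydroperoxy enone | C=C1CC/C=C(C)/CC[C@H]2[C@H]1C[C@]2(C)C(=O)/C=C\[C@](C)(COC(C)=O)OO | intermediate
39 | peroxy-hemiketal with C4=C5 alkene (C12 R, C15 R; core 1S,9R,11S) | C=C1CC/C=C(C)/CC[C@H]2[C@H]1C[C@]2(C)[C@@]1(O)C=C[C@](C)(COC(C)=O)OO1 | intermediate
40 | CNP0169860.1 | C=C1CC[C@@H]2O[C@@]2(C)CC[C@H]2[C@H]1C[C@]2(C)[C@@]1(O)C=C[C@](C)(COC(C)=O)OO1 | target

Total step count: 22. Longest linear sequence: 16 steps (steps 2–5, 7–14, 19–22).

Steps most likely to fail

Step 11 (nine-membered ring closure). Ionisation of the aryl ether may be slow, oligomerisation may compete with closure of the strained E-ring, and the π-allyl may be attacked at its tertiary terminus or lose its geometry by π–σ–π isomerisation. The fallback replaces the π-allyl chemistry by an SN2 closure and sets out from 22: (NH4)2Ce(NO3)6 in MeCN/H2O removes the 4-methoxyphenyl group to give the allylic alcohol F1; CBr4/PPh3 converts it into the allylic bromide F2; Cs2CO3 in MeCN under high dilution then closes the ring by intramolecular C-alkylation of the β-keto sulfone with fixed alkene geometry, returning to 23.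

Step 21 (E→Z isomerisation and hemiketal closure). The photoisomerisation may stall at a photostationary mixture, the O–O bond may be photolysed, or the excited enone may isomerise the ring alkene. The fallback closes the ring first and forms the cis alkene inside it, setting out from 34: PPTS in MeOH frees the hydroperoxide, which adds to the C12 ketone and is fixed as the methyl peroxyketal, the 5-hydroxy-3-methoxy-1,2-dioxane F3; Martin sulfurane in CH2Cl2 dehydrates the secondary alcohol toward C13 (the only β-hydrogens) to the 3-methoxy-3,6-dihydro-1,2-dioxin F4; AcOH/H2O/THF hydrolyses the methyl ketal and returns to 39.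

Step 7 (enolate alkylation). The homoallylic triflate may ionise with alkene participation, O-alkylation may compete, and proton transfer between enolate and product may erode regiocontrol at the hindered C1. The fallback builds the chain by cross-coupling and sets out from 15 (generated from 14): alkylation with 2-[(tert-butyldimethylsilyl)oxy]ethyl trifluoromethanesulfonate, a triflate that cannot ionise with participation, gives the silyl ether F5; n-Bu4NF gives the alcohol F6; I2/PPh3/imidazole gives the iodide F7; zinc insertion (Zn, LiCl, THF) and Negishi coupling with PdCl2(dppf) and the vinyl iodide F8 (from (E)-3-iodobut-2-en-1-ol and 7 by Mitsunobu etherification) forms the C3–C4 bond with retention of alkene geometry and returns to 16.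

Further compounds
F1 | step 11 | allylic alcohol from 22 (aryl ether replaced by OH) | O=C(CS(=O)(=O)c1ccccc1)[C@@H]1C[C@](C)(C(=C)[Si](C)(C)Cc2ccccc2)[C@H]1CC/C(C)=C/CO
F2 | step 11 | allylic bromide from F1 | O=C(CS(=O)(=O)c1ccccc1)[C@@H]1C[C@](C)(C(=C)[Si](C)(C)Cc2ccccc2)[C@H]1CC/C(C)=C/CBr
F3 | step 21 | 5-hydroxy-3-methoxy-1,2-dioxane (methyl peroxyketal at C12, OH at C14, epimers) | C=C1CC/C=C(C)/CC[C@H]2[C@H]1C[C@]2(C)C1(OC)CC(O)[C@](C)(COC(C)=O)OO1
F4 | step 21 | 3-methoxy-3,6-dihydro-1,2-dioxin (methyl peroxyketal of 39) | C=C1CC/C=C(C)/CC[C@H]2[C@H]1C[C@]2(C)C1(OC)C=C[C@](C)(COC(C)=O)OO1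
F5 | step 7 | (2R,3S)-3-[1-(benzyldimethylsilyl)ethenyl]-2-{2-[(tert-butyldimethylsilyl)oxy]ethyl}-3-methylcyclopentan-1-one | O=C1CC[C@](C)(C(=C)[Si](C)(C)Cc2ccccc2)[C@H]1CCO[Si](C)(C)C(C)(C)C
F6 | step 7 | (2R,3S)-3-[1-(benzyldimethylsilyl)ethenyl]-2-(2-hydroxyethyl)-3-methylcyclopentan-1-one | O=C1CC[C@](C)(C(=C)[Si](C)(C)Cc2ccccc2)[C@H]1CCO
F7 | step 7 | (2R,3S)-3-[1-(benzyldimethylsilyl)ethenyl]-2-(2-iodoethyl)-3-methylcyclopentan-1-one | O=C1CC[C@](C)(C(=C)[Si](C)(C)Cc2ccccc2)[C@H]1CCI
F8 | step 7 | (E)-1-[(3-iodobut-2-en-1-yl)oxy]-4-methoxybenzene | COc1ccc(OC/C=C(C)/I)cc1
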